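The route rests on cutting the C5′–C6′ bond (chain numbered C1′–C19′ outward from ring carbon C3) inside the unfunctionalised thirteen-methylene tether that separates the dihydroxyquinone ring from the C14′=C15′ E-olefin. Since nothing marks this CH2–CH2 bond, it is forged by a one-pot hydroboration/alkyl–alkyl Suzuki–Miyaura coupling. The terminal olefin C4′=C5′ of a pent-4-enyl-tetramethoxybenzene (the masked quinone) becomes a C5′ borane nucleophile, which is joined to C6′ of (E)-14-bromotetradec-5-ene. C6′ is the former carboxyl carbon of myristelaidic acid, so the E-olefin arrives ready-made. Oxidative demethylation and hydrolysis then unveil the 2,5-dihydroxy-1,4-benzoquinone.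

Key step: step 4

Remark: myristelaidic acid, (9E)-tetradec-9-enoic acid, is taken as a catalogue fatty acid; its E-olefin is carried through all steps untouched and becomes C14′=C15′ of the target.

Step 1
Reactants: 1 1,2,4,5-tetramethoxybenzene; 2 5-bromopent-1-ene
Product: 4 1,2,4,5-tetramethoxy-3-(pent-4-en-1-yl)benzene, via aryllithium 3 (not isolated)
Conditions: n-BuLi, TMEDA, THF, 0 °C → rt; then 2, DMPU, −78 °C → rt
Reagents that add atoms: none
Why: Directed ortho-lithiation between two methoxy groups gives aryllithium 3, which should displace the primary bromide of 2 by SN2 alkylation, the polar co-solvent favouring substitution over elimination.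

Step 2
Reactants: 5 myristelaidic acid, (9E)-tetradec-9-enoic acid
Product: 6 (9E)-tetradec-9-en-1-ol
Conditions: LiAlH4, THF, 0 °C → rt; H2O, aq. NaOH work-up
Reagents that add atoms: none
Why: Hydride reduction of a carboxylic acid to the primary alcohol with LiAlH4 leaves an isolated, unactivated olefin untouched, so the E geometry is retained.

Step 3
Reactants: 6 (9E)-tetradec-9-en-1-ol
Product: 7 (5E)-14-bromotetradec-5-ene
Conditions: CBr4, PPh3, CH2Cl2, 0 °C → rt
Reagents that add atoms: carbon tetrabromide, BrC(Br)(Br)Br
Why: The Appel reaction converts the primary alcohol into the bromide by SN2 displacement of an alkoxyphosphonium under neutral conditions that cannot isomerise the remote olefin.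

Step 4
Reactants: 4 1,2,4,5-tetramethoxy-3-(pent-4-en-1-yl)benzene; 7 (5E)-14-bromotetradec-5-ene
Product: 9 1,2,4,5-tetramethoxy-3-[(14E)-nonadec-14-en-1-yl]benzene, via B-alkyl-9-BBN borane 8 (not isolated)
Conditions: 4 (1.3 equiv), 9-BBN (1.25 equiv), THF, rt; then 7 (1.0 equiv), Pd(OAc)2 (4 mol %), PCy3 (8 mol %), K3PO4·H2O, THF, rt
Reagents that add atoms: none
Why: 9-BBN adds anti-Markovnikov across C4′=C5′ of 4, the only olefin then in the flask, to put boron on C5′ (8); hydroxide from K3PO4·H2O turns 8 into a borate, Pd(0)/PCy3 inserts into the C6′–Br bond of 7 by SN2-type oxidative addition, and B-to-Pd transfer of the primary alkyl group followed by reductive elimination forms the C5′–C6′ bond. The closest known reaction type is the room-temperature alkyl–alkyl Suzuki–Miyaura coupling of B-alkyl-9-BBN reagents with primary alkyl bromides that carry β-hydrogens under Pd(OAc)2/PCy3 catalysis. No ring is closed and no stereocentre is created; the E geometry of C14′=C15′ is brought in with 7 and lies eight carbons from the reacting centre. The step needs regioselective hydroboration, which the monosubstituted terminal olefin and the bulky borane secure, and it needs the E-olefin to stay unhydroborated, which is secured by consuming all B–H with a slight excess of 4 before 7 is added. It also needs reductive elimination to outrun β-hydride elimination, which the bulky electron-rich PCy3 ligand provides, and transfer of only the primary chain, which the secondary bridgehead B–C bonds of the BBN cage guarantee. The four methyl ethers keep the masked quinone inert to borane, base and Pd(0).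

Step 5
Reactants: 9 1,2,4,5-tetramethoxy-3-[(14E)-nonadec-14-en-1-yl]benzene
Product: 10 2,5-dimethoxy-3-[(14E)-nonadec-14-en-1-yl]cyclohexa-2,5-diene-1,4-dione
Conditions: CAN (2.5 equiv), MeCN/THF/H2O, 0 °C
Reagents that add atoms: water, O (supplies both quinone carbonyl oxygens)
Why: CAN oxidative demethylation of the very electron-rich tetraalkoxyarene (radical cation, attack of water at a para-related pair of methoxy-bearing carbons, loss of two MeOH) should give the p-quinone; by the symmetry of the 1,2,4,5-pattern both para modes give the same 2,5-dimethoxyquinone, and the isolated E-olefin is much harder to oxidise.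

Step 6
Reactants: 10 2,5-dimethoxy-3-[(14E)-nonadec-14-en-1-yl]cyclohexa-2,5-diene-1,4-dione
Product: 12 2,5-dihydroxy-3-[(14E)-nonadec-14-en-1-yl]cyclohexa-2,5-diene-1,4-dione, via disodium quinone-diolate 11 (not isolated)
Conditions: 2 M aq. NaOH, EtOH, argon, 70 °C; then 2 M HCl, 0 °C
Reagents that add atoms: sodium hydroxide, [Na+].[OH-]
Why: Each methoxy group is a vinylogous methyl ester, so hydroxide adds at C2 and C5 and expels methoxide (addition–elimination, saponification of a vinylogous ester) to give the stabilised dianion 11, which acid protonates to the dihydroxyquinone while the remote olefin is untouched.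

Compound list
1 | 1,2,4,5-tetramethoxybenzene | COc1cc(OC)c(OC)cc1OC | starting material
2 | 5-bromopent-1-ene | C=CCCCBr | starting material
3 | (2,3,5,6-tetramethoxyphenyl)lithium | [Li]c1c(OC)c(OC)cc(OC)c1OC | intermediate
4 | 1,2,4,5-tetramethoxy-3-(pent-4-en-1-yl)benzene | C=CCCCc1c(OC)c(OC)cc(OC)c1OC | intermediate
5 | myristelaidic acid, (9E)-tetradec-9-enoic acid | CCCC/C=C/CCCCCCCC(=O)O | starting material
6 | (9E)-tetradec-9-en-1-ol | CCCC/C=C/CCCCCCCCO | intermediate
7 | (5E)-14-bromotetradec-5-ene | CCCC/C=C/CCCCCCCCBr | intermediate
8 | 9-[5-(2,3,5,6-tetramethoxyphenyl)pentyl]-9-borabicyclo[3.3.1]nonane | COc1cc(OC)c(OC)c(CCCCCB2C3CCCC2CCC3)c1OC | intermediate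
9 | 1,2,4,5-tetramethoxy-3-[(14E)-nonadec-14-en-1-yl]benzene | CCCC/C=C/CCCCCCCCCCCCCc1c(OC)c(OC)cc(OC)c1OC | intermediate
10 | 2,5-dimethoxy-3-[(14E)-nonadec-14-en-1-yl]cyclohexa-2,5-diene-1,4-dione | CCCC/C=C/CCCCCCCCCCCCCC1=C(OC)C(=O)C=C(OC)C1=O | intermediate
11 | disodium 3-[(14E)-nonadec-14-en-1-yl]-3,6-dioxocyclohexa-1,4-diene-1,4-diolate (disodium salt of 12) | CCCC/C=C/CCCCCCCCCCCCCC1=C([O-])C(=O)C=C([O-])C1=O.[Na+].[Na+] | intermediate
12 | 2,5-dihydroxy-3-[(14E)-nonadec-14-en-1-yl]cyclohexa-2,5-diene-1,4-dione | CCCC/C=C/CCCCCCCCCCCCCC1=C(O)C(=O)C=C(O)C1=O | target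

Total step count: 6
Longest linear sequence: 5 steps (steps 2, 3, 4, 5 and 6, from myristelaidic acid 5)

Steps most likely to fail

Step 4. β-Hydride elimination from the alkylpalladium formed from 7, slow transmetalation with protodeboronation of 8, or palladium hydride migration along the chain would lower the coupling efficiency and could erode the olefin geometry. The fallback forms the same C5′–C6′ bond by a copper-catalysed Grignard/alkyl bromide coupling. It sets out from aryllithium 3 (made from 1 as in step 1) and bromide 7 and comes back to the route at 9. Aryllithium 3 would be alkylated with an excess of 1,5-dibromopentane in THF/DMPU to give 3-(5-bromopentyl)-1,2,4,5-tetramethoxybenzene F1. F1 would be converted with magnesium turnings in THF into [5-(2,3,5,6-tetramethoxyphenyl)pentyl]magnesium bromide F2. F2 would then be coupled with 7 under Li2CuCl4 catalysis (THF, −20 °C → rt) to give 9.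

Step 5. Over-oxidation, competing formation of the ortho-quinone or of oxidative dimers, and attack of cerium(IV)/nitrate on the olefin could consume material. The fallback avoids a metal oxidant altogether. It sets out from 9 and comes back to the route at 12, replacing steps 5 and 6. Exhaustive O-demethylation of 9 with BBr3 (CH2Cl2, −78 → 0 °C) would give 3-[(14E)-nonadec-14-en-1-yl]benzene-1,2,4,5-tetrol F3. F3 should autoxidise in air during a mildly basic aqueous work-up (aq. NaHCO3/EtOAc, then acidification) to the dihydroxyquinone 12.

Step 1. Dehydrobromination of 2 by the hindered, basic aryllithium and incomplete lithiation would return 1 and waste the bromide. The fallback replaces the SN2 alkylation by an sp2–sp3 cross-coupling. It sets out from aryllithium 3 and comes back to the route at 4. Aryllithium 3 would be quenched with iodine (THF, −78 °C) to give 3-iodo-1,2,4,5-tetramethoxybenzene F4. Negishi coupling of F4 with commercial pent-4-enylzinc bromide (Pd(OAc)2/SPhos, THF, 50 °C) would give 4.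

Further compounds
F1 | step 4 | 3-(5-bromopentyl)-1,2,4,5-tetramethoxybenzene | COc1cc(OC)c(OC)c(CCCCCBr)c1OC
F2 | step 4 | [5-(2,3,5,6-tetramethoxyphenyl)pentyl]magnesium bromide | COc1cc(OC)c(OC)c(CCCCC[Mg]Br)c1OC
F3 | step 5 | 3-[(14E)-nonadec-14-en-1-yl]benzene-1,2,4,5-tetrol | CCCC/C=C/CCCCCCCCCCCCCc1c(O)c(O)cc(O)c1O
F4 | step 1 | 3-iodo-1,2,4,5-tetramethoxybenzene | COc1cc(OC)c(OC)c(I)c1OC
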